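The numbers in the tables stem from a simulated flask from invented constants, and the scatter is random.

Substrate charged cannot vanish, so what the birch run does not show at 20.0 min, 38.0 % of the charge, sits in some unread form.

| flask | substrate | partner | remark | time |
|---|---|---|---|---|
| birch | 0.10 M | 0.95 equiv | run made earlier |  |
| cedar | 0.10 M | 0.47 equiv | run made earlier |  |
| teal | 0.10 M (fed, over 20.0 min) | 0.950 equiv | all but substrate at the start; substrate goes in evenly over 20.0 min, the run ends at 20 min | 20 min |
| grey | 0.10 M | 0.950 equiv (fed, over 20.0 min) | all but partner at the start; partner goes in evenly over 20.0 min, the run ends at 20 min | 20 min |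
| red | 0.10 M | 0.950 equiv | a single well-mixed tank run continuously and read at steady state, 20 min in it on average |  |
| ochre | 0.10 M | 0.950 equiv | everything together in a closed stirred flask, run for 20 min | 20 min |

| run | time / min | target / % | substrate / % |
|---|---|---|---|
| birch | 1.50 | 1 | 76 |
| birch | 3.00 | 1 | 59 |
| birch | 6.00 | 7 | 49 |
| birch | 10.0 | 17 | 36 |
| birch | 20.0 | 25 | 37 |
| cedar | 0.333 | 0 | 93 |
| cedar | 0.667 | 0 | 90 |
| cedar | 1.00 | 0 | 85 |
| cedar | 2.00 | 0 | 75 |
| cedar | 4.00 | 2 | 61 |

(standard deviation of a reading: 2 percentage points)

- the stated concentrations are those of everything mixed, before any reaction; amounts are the same in each set-up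
- the feed brings no volume worth counting
- the earlier runs were made in a closed, stirred flask

- order of the set-ups by the amount of target at the outlet or at the end, in percent of the substrate put in, highest first (teal / grey / red / ochre)
- amount of target at the outlet or at the end, in percent of the substrate put in, teal
- amount of target at the outlet or at the end, in percent of the substrate put in, grey
- amount of target at the outlet or at the end, in percent of the substrate put in, red
- amount of target at the outlet or at the end, in percent of the substrate put in, ochre

1. Cedar, with 0.47 equiv of partner, reads 61 % substrate at 4.00 min. Birch, with 0.95 equiv, reads 59 % at 3.00 min and 49 % at 6.00 min. So I take the fall of free substrate as a step that does not wait for partner.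

2. The last birch readings flatten near 37.0 %, and taking that as the plateau, the reading at 3.00 min gives a relaxation rate of 0.351 min⁻¹, itself a reading with scatter.

3. I assume target grows with free substrate times partner. I define the contact share as a run's time-average of that product, divided by the same average for the closed flask. Ochre is the birch recipe, so I put it at the birch reading, 25 %.

4. First estimate: with flat substrate, either feed gives half the contact, so teal and grey tie at 12.5 %.

5. Objection: substrate is not flat. Over the run, rate times time is 7.01, and the early excess adds 8.98 % to the closed flask's average of 46.0 %. Teal's fresh substrate enters beside partner charged from the start, but grey's early substrate meets partner that is still being fed. The shares become 0.570 for teal and 0.430 for grey, so the tie breaks: teal 14.2 %, grey 10.8 %.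

6. Objection: partner falls as target forms, and target lags. I have not reckoned either, so the order stays an estimate. By the same reckoning, red's tank holds 44.9 % free substrate, but its partner stands at outlet level. I place red below ochre and above teal, without a number.

The forecast says ochre > red > grey > teal, with teal 12 %, grey 15 %, red 20 %, ochre 25 %; grey gets its figure “since partner averages half its charge”. There we differ: my order puts teal above grey.

The flasks give ochre > red > teal > grey: teal 13.6 %, grey 10.3 %, red 16.6 %, ochre 22.2 %.

    substrate + partner ⇌ intermediate A (K = 7.90 M⁻¹, k = 0.472 M⁻¹ min⁻¹)
    partner + intermediate A → target (k = 4.45 M⁻¹ min⁻¹)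
    substrate ⇌ dormant form (K = 1.13, k = 0.147 min⁻¹)
    partner + intermediate A ⇌ intermediate B (K = 300 M⁻¹, k = 0.0980 M⁻¹ min⁻¹)

Grey's contact share times ochre's result gives 9.55 % for grey, against the 10.3 % it made. The neighbouring flask is grey with 0.17 M of substrate, the equivalents held, so both charges rise by 1.70. My assumed product then grows by that factor squared, and target in percent of the larger charge by that factor once, which gives 16.2 %. That neighbouring flask ends with 35.1 % substrate and 16.6 % target.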